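Everything rests on building ring A last. In the flavanone the C4a=C8a bond lies α,β to the C4 ketone with O1 on C8a. The C5 and C7 hydroxyls are meta to each other. Together this is the imprint of a 1,1,3-trioxygenated butadiene on a polarised enone. The precursor is therefore an enantiopure (S)-2-aryl-5-(p-tolylsulfinyl)-2,3-dihydropyran-4-one that already carries C2 and the finished, bis-silylated diprenyl ring B. With the bis(silyl) dienolate of methyl acetoacetate it forms C8–C8a and C4a–C5. Loss of sulfenic acid and methanol aromatises the new carbocycle in the same flask. C2 stems from a catalytic asymmetric hetero-Diels–Alder reaction, and sulfur is installed before the prenyl groups.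

Key step: step 10

**Remarks**
- Abbreviations: TBS = tert-butyldimethylsilyl, TMS = trimethylsilyl, Tol = p-tolyl.
- Numbering: flavanone numbering, with primes for ring B, is used for positions. Pyranone C5 is flavanone C4a and pyranone C6 is C8a.
- Assumption: the titanium complex of the (S)-configured ligand is taken to direct the diene to the Si face of aldehyde 5, which gives 2S. Should the opposite sense be found, the (R)-ligand is used and nothing else changes.
- Order of events: a sulfenyl chloride adds to a trisubstituted alkene faster than to a vinylogous ester. Sulfur is therefore put on the dibromide and the prenyl groups follow.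
- Role of the bromines: they make the aldehyde more electrophilic and hold back ionisation of the benzylic C2–O1 bond in the two acidic operations.
- Oxidation and key step: the sulfide is oxidised with a reagent that does not epoxidise alkenes. The sulfoxide is used as a mixture of sulfur epimers. The key step runs without Lewis acid, because C2–O1 is a p-silyloxybenzylic bond to a good leaving group.

**Step 1**
Reactants: 1 vanillin
Product: 3 5,6-dibromovanillin (= 2,3-dibromo-4-hydroxy-5-methoxybenzaldehyde), via 5-bromovanillin 2 (not isolated)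
Conditions: Br2 (1.05 equiv), AcOH, rt; then Fe powder (5 mol %), Br2 (1.2 equiv), 50 °C
Reagents that add atoms: bromine, BrBr
Why: Electrophilic aromatic bromination in which the free phenol directs the first bromine ortho to itself (C5) and, under iron catalysis, the methoxy group directs the second para to itself (C6), the established access to this known dibromide.

**Step 2**
Reactants: 3 5,6-dibromovanillin
Product: 4 2,3-dibromo-4,5-dihydroxybenzaldehyde
Conditions: AlCl3 (1.5 equiv), pyridine (4.5 equiv), CH2Cl2, reflux; then 2 M HCl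
Reagents that add atoms: none
Why: Lewis-acid-assisted aryl methyl ether cleavage, in which aluminium chelated between the neighbouring phenoxide and methoxy oxygens activates the O–CH3 bond for SN2 attack by pyridine, a standard demethylation of 5-substituted vanillins that spares the aldehyde and the C–Br bonds.

**Step 3**
Reactants: 4 2,3-dibromo-4,5-dihydroxybenzaldehyde
Product: 5 2,3-dibromo-4,5-bis(tert-butyldimethylsilyloxy)benzaldehyde
Conditions: TBSCl (2.6 equiv), imidazole (5 equiv), DMF, rt
Reagents that add atoms: tert-butyldimethylsilyl chloride, CC(C)(C)[Si](C)(C)Cl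
Why: Imidazole-promoted silylation of phenols; TBS should survive titanium catalysis, brief TFA, the sulfenyl chloride, palladium at 105 °C and dilute acid, yet leaves with buffered fluoride, so that no strong acid ever meets a free phenol ortho to a prenyl group.

**Step 4**
Reactants: 5 2,3-dibromo-4,5-bis(tert-butyldimethylsilyloxy)benzaldehyde; 6 (E)-1-methoxy-3-(trimethylsilyloxy)buta-1,3-diene
Product: 8 (S)-2-[2,3-dibromo-4,5-bis(tert-butyldimethylsilyloxy)phenyl]-2,3-dihydro-4H-pyran-4-one, via silylated aldol adduct 7 (not isolated)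
Conditions: (S)-H8-BINOL (22 mol %), Ti(OiPr)4 (20 mol %), 4 Å MS, toluene, 0 °C; then TFA (0.2 equiv), CH2Cl2, 0 °C
Reagents that add atoms: none
Why: Catalytic asymmetric hetero-Diels–Alder reaction of the Mukaiyama-aldol/cyclisation type, in which the chiral titanium binaphtholate binds the aldehyde and leaves its Si face open to the diene terminus, which sets C2 as S, and acid then closes the ring by oxa-Michael addition and loss of methanol without touching the C2–O bond.

**Step 5**
Reactants: 8 (S)-2-[2,3-dibromo-4,5-bis(tert-butyldimethylsilyloxy)phenyl]-2,3-dihydro-4H-pyran-4-one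
Product: 10 (S)-2-[2,3-dibromo-4,5-bis(tert-butyldimethylsilyloxy)phenyl]-5-(p-tolylthio)-2,3-dihydro-4H-pyran-4-one, via chloro sulfide adduct 9 (not isolated)
Conditions: (TolS)2 (0.55 equiv), SO2Cl2 (0.55 equiv), CH2Cl2, 0 °C; then 8, −78 → 0 °C; then Et3N (1.5 equiv), 0 °C
Reagents that add atoms: di-p-tolyl disulfide, Cc1ccc(SSc2ccc(C)cc2)cc1; sulfuryl chloride, O=S(=O)(Cl)Cl (its chlorine is found only in 9)
Why: Electrophilic α-sulfenylation of a vinylogous ester by addition–elimination, with sulfur going to the nucleophilic pyranone C5 (C4a), chloride to the oxocarbenium carbon C6 (C8a) and triethylamine removing HCl through the acidic H-5, the pattern of α-halogenation of dihydropyranones and of 2-sulfenylation of glycals, at a stage where no other alkene is present.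

**Step 6**
Reactants: 10 (S)-2-[2,3-dibromo-4,5-bis(tert-butyldimethylsilyloxy)phenyl]-5-(p-tolylthio)-2,3-dihydro-4H-pyran-4-one; 11 tributyl(3-methylbut-2-enyl)stannane
Product: 13 (S)-2-[4,5-bis(tert-butyldimethylsilyloxy)-2,3-bis(3-methylbut-2-enyl)phenyl]-5-(p-tolylthio)-2,3-dihydro-4H-pyran-4-one, via monoprenyl bromide 12 (not isolated)
Conditions: 11 (3 equiv), Pd(PPh3)4 (10 mol %), toluene, 105 °C, Ar, dark
Reagents that add atoms: none
Why: Twofold Migita–Kosugi–Stille allylation under neutral, fluoride-free conditions, in which each aryl–palladium species takes the prenyl group from tin and reductive elimination at the unsubstituted allyl terminus gives the linear prenyl arene, while the aryl silyl ethers, the vinyl sulfide and the base-sensitive C2 centre are left alone.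

**Step 7**
Reactants: 13 (S)-2-[4,5-bis(tert-butyldimethylsilyloxy)-2,3-bis(3-methylbut-2-enyl)phenyl]-5-(p-tolylthio)-2,3-dihydro-4H-pyran-4-one
Product: 14 (S)-2-[4,5-bis(tert-butyldimethylsilyloxy)-2,3-bis(3-methylbut-2-enyl)phenyl]-5-(p-tolylsulfinyl)-2,3-dihydro-4H-pyran-4-one (mixture of sulfur epimers, used as such)
Conditions: 2-(phenylsulfonyl)-3-phenyloxaziridine (1.05 equiv), CH2Cl2, 0 °C → rt
Reagents that add atoms: 2-(phenylsulfonyl)-3-phenyloxaziridine, O=S(=O)(c1ccccc1)N1OC1c1ccccc1
Why: Chemoselective sulfide-to-sulfoxide oxidation with an N-sulfonyloxaziridine, a neutral aprotic oxygen donor that attacks sulfur at or below room temperature, epoxidises unactivated alkenes only on prolonged heating and oxidises sulfoxides far more slowly, so both prenyl groups should survive and no sulfone form; the sulfur centre is uncontrolled and is lost in step 10.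

**Step 8**
Reactants: 15 methyl acetoacetate
Product: 16 methyl 3-(trimethylsilyloxy)but-2-enoate
Conditions: TMSCl (1.5 equiv), Et3N (1.6 equiv), hexane, rt
Reagents that add atoms: chlorotrimethylsilane, C[Si](C)(C)Cl
Why: O-Silylation of the enol of a β-keto ester, the standard first stage in the preparation of 1,3-bis(silyloxy)dienes.

**Step 9**
Reactants: 16 methyl 3-(trimethylsilyloxy)but-2-enoate
Product: 17 1-methoxy-1,3-bis(trimethylsilyloxy)buta-1,3-diene
Conditions: LDA (1.15 equiv), THF, −78 °C; TMSCl (1.3 equiv), −78 °C → rt; used freshly distilled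
Reagents that add atoms: chlorotrimethylsilane, C[Si](C)(C)Cl
Why: γ-Deprotonation of the silyloxycrotonate and O-silylation of the resulting ester dienolate, the standard second stage of the same preparation.

**Step 10**
Reactants: 14 (S)-2-[4,5-bis(tert-butyldimethylsilyloxy)-2,3-bis(3-methylbut-2-enyl)phenyl]-5-(p-tolylsulfinyl)-2,3-dihydro-4H-pyran-4-one; 17 1-methoxy-1,3-bis(trimethylsilyloxy)buta-1,3-diene
Product: 21 (S)-4',5'-bis-O-(tert-butyldimethylsilyl)abyssinin III, via cycloadduct 18 (not isolated), via cyclohexadiene ketal 19 (not isolated), via bis-TMS ether 20 (not isolated)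
Conditions: 17 (3 equiv), toluene, 0 °C → rt, then 80 °C; then THF–0.5 M aq HCl, 0 °C
Reagents that add atoms: none
Why: Proposed new method: the CH2 terminus of ketene-acetal diene 17, its most nucleophilic carbon, should bond to C8a, the carbon made electrophilic by both the C4 carbonyl and the sulfinyl group, and the α-sulfinyl enolate carbon C4a then closes on the dioxy-stabilised cationic carbon C5, so that ring A forms as a six-membered carbocycle by a strongly asynchronous [4+2] addition (6-(enolexo)-exo-trig in the stepwise limit). In cis-fused 18 the sulfinyl group and H-8a, which are cis on the dienophile, remain syn, so thermal sulfoxide syn-elimination restores C4a=C8a (19), loss of methanol from the C5 ketal together with a C8 proton gives the aromatic bis-TMS ether 20, and dilute acid frees the two phenols while the aryl TBS ethers stay. The closest known reactions are the cycloaddition–aromatisation of 1,1,3-trioxygenated dienes with halo- and sulfinylquinones and of oxygenated dienes with chromones bearing an acceptor at C3 (xanthone synthesis), whereas a monocyclic 5-sulfinyl-2,3-dihydropyran-4-one has not been used in this way. No stereocentre is created for keeps, since the new sp3 centres of 18 are erased on aromatisation, and C2 is a spectator that only base, Lewis acid or ionising media could endanger, hence neutral toluene and no promoter. The selectivity needed is regiochemical (C8 to C8a and C5 to C4a, which puts the hydroxyls on C5 and C7) and is secured by the matched polarity of the two partners, and ring closure must also outrun expulsion of O1 from the first-formed enolate, which the non-polar medium and the adjacent cationic C5 should favour. The excess of 17 also scavenges the sulfenic acid and keeps it away from the prenyl groups and the electron-rich new ring.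

**Step 11**
Reactants: 21 (S)-4',5'-bis-O-(tert-butyldimethylsilyl)abyssinin III
Product: 22 abyssinin III, (S)-2-[4,5-dihydroxy-2,3-bis(3-methylbut-2-enyl)phenyl]-5,7-dihydroxychroman-4-one
Conditions: TBAF (2.2 equiv), AcOH (3 equiv), THF, 0 °C, Ar
Reagents that add atoms: none
Why: Fluoride-induced cleavage of aryl silyl ethers, with acetic acid protonating the phenoxides as they form, so that the flavanone sees neither base (no retro-oxa-Michael opening to the chalcone, hence no racemisation at C2) nor an acid strong enough to cyclise the 3'-prenyl group onto the 4'-hydroxyl.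

**Compound list**

1 | vanillin | COc1cc(C=O)ccc1O | starting material
2 | 5-bromovanillin | COc1cc(C=O)cc(Br)c1O | intermediate
3 | 5,6-dibromovanillin (2,3-dibromo-4-hydroxy-5-methoxybenzaldehyde) | COc1cc(C=O)c(Br)c(Br)c1O | intermediate
4 | 2,3-dibromo-4,5-dihydroxybenzaldehyde | O=Cc1cc(O)c(O)c(Br)c1Br | intermediate
5 | 2,3-dibromo-4,5-bis(tert-butyldimethylsilyloxy)benzaldehyde | O=Cc1cc(O[Si](C)(C)C(C)(C)C)c(O[Si](C)(C)C(C)(C)C)c(Br)c1Br | intermediate
6 | (E)-1-methoxy-3-(trimethylsilyloxy)buta-1,3-diene | CO/C=C/C(=C)O[Si](C)(C)C | starting material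
7 | (S,E)-5-[2,3-dibromo-4,5-bis(TBSO)phenyl]-1-methoxy-5-(trimethylsilyloxy)pent-1-en-3-one | CO/C=C/C(=O)C[C@H](O[Si](C)(C)C)c1cc(O[Si](C)(C)C(C)(C)C)c(O[Si](C)(C)C(C)(C)C)c(Br)c1Br | intermediate
8 | (S)-2-[2,3-dibromo-4,5-bis(TBSO)phenyl]-2,3-dihydro-4H-pyran-4-one | Brc1c([C@@H]2CC(=O)C=CO2)cc(O[Si](C)(C)C(C)(C)C)c(O[Si](C)(C)C(C)(C)C)c1Br | intermediate
9 | (2S)-6-chloro-2-[2,3-dibromo-4,5-bis(TBSO)phenyl]-5-(p-tolylthio)tetrahydropyran-4-one (C5 and C6 transient, not defined) | Brc1c([C@@H]2CC(=O)C(Sc3ccc(C)cc3)C(Cl)O2)cc(O[Si](C)(C)C(C)(C)C)c(O[Si](C)(C)C(C)(C)C)c1Br | intermediate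
10 | (S)-2-[2,3-dibromo-4,5-bis(TBSO)phenyl]-5-(p-tolylthio)-2,3-dihydro-4H-pyran-4-one | Brc1c([C@@H]2CC(=O)C(Sc3ccc(C)cc3)=CO2)cc(O[Si](C)(C)C(C)(C)C)c(O[Si](C)(C)C(C)(C)C)c1Br | intermediate
11 | tributyl(3-methylbut-2-enyl)stannane | CC(C)=CC[Sn](CCCC)(CCCC)CCCC | starting material
12 | (S)-2-[3-bromo-4,5-bis(TBSO)-2-prenylphenyl]-5-(p-tolylthio)-2,3-dihydro-4H-pyran-4-one (order of the two couplings immaterial, one isomer drawn) | CC(C)=CCc1c([C@@H]2CC(=O)C(Sc3ccc(C)cc3)=CO2)cc(O[Si](C)(C)C(C)(C)C)c(O[Si](C)(C)C(C)(C)C)c1Br | intermediate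
13 | (S)-2-[4,5-bis(TBSO)-2,3-diprenylphenyl]-5-(p-tolylthio)-2,3-dihydro-4H-pyran-4-one | CC(C)=CCc1c([C@@H]2CC(=O)C(Sc3ccc(C)cc3)=CO2)cc(O[Si](C)(C)C(C)(C)C)c(O[Si](C)(C)C(C)(C)C)c1CC=C(C)C | intermediate
14 | (S)-2-[4,5-bis(TBSO)-2,3-diprenylphenyl]-5-(p-tolylsulfinyl)-2,3-dihydro-4H-pyran-4-one (both sulfur epimers form, one drawn) | CC(C)=CCc1c([C@@H]2CC(=O)C([S@](=O)c3ccc(C)cc3)=CO2)cc(O[Si](C)(C)C(C)(C)C)c(O[Si](C)(C)C(C)(C)C)c1CC=C(C)C | intermediate
15 | methyl acetoacetate | COC(=O)CC(C)=O | starting material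
16 | methyl 3-(trimethylsilyloxy)but-2-enoate (geometry immaterial, Z drawn) | COC(=O)/C=C(/C)O[Si](C)(C)C | intermediate
17 | 1-methoxy-1,3-bis(trimethylsilyloxy)buta-1,3-diene (geometry immaterial, one drawn) | CO/C(O[Si](C)(C)C)=C\C(=C)O[Si](C)(C)C | intermediate
18 | (2S)-2-aryl-5-methoxy-4a-(p-tolylsulfinyl)-5,7-bis(trimethylsilyloxy)-2,3,4a,5,8,8a-hexahydrochromen-4-one, cis-fused (C4a, C5, C8a and S transient, not drawn) | CC(C)=CCc1c([C@@H]2CC(=O)C3(S(=O)c4ccc(C)cc4)C(CC(O[Si](C)(C)C)=CC3(OC)O[Si](C)(C)C)O2)cc(O[Si](C)(C)C(C)(C)C)c(O[Si](C)(C)C(C)(C)C)c1CC=C(C)C | intermediate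
19 | (2S)-2-aryl-5-methoxy-5,7-bis(trimethylsilyloxy)-2,3,5,8-tetrahydrochromen-4-one (C5 transient, not drawn) | CC(C)=CCc1c([C@@H]2CC(=O)C3=C(CC(O[Si](C)(C)C)=CC3(OC)O[Si](C)(C)C)O2)cc(O[Si](C)(C)C(C)(C)C)c(O[Si](C)(C)C(C)(C)C)c1CC=C(C)C | intermediate
20 | (S)-5,7-bis-O-TMS-4',5'-bis-O-TBS-abyssinin III | CC(C)=CCc1c([C@@H]2CC(=O)c3c(O[Si](C)(C)C)cc(O[Si](C)(C)C)cc3O2)cc(O[Si](C)(C)C(C)(C)C)c(O[Si](C)(C)C(C)(C)C)c1CC=C(C)C | intermediate
21 | (S)-4',5'-bis-O-TBS-abyssinin III | CC(C)=CCc1c([C@@H]2CC(=O)c3c(O)cc(O)cc3O2)cc(O[Si](C)(C)C(C)(C)C)c(O[Si](C)(C)C(C)(C)C)c1CC=C(C)C | intermediate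
22 | abyssinin III, (2S) | CC(C)=CCc1c([C@@H]2CC(=O)c3c(O)cc(O)cc3O2)cc(O)c(O)c1CC=C(C)C | target

Total step count: 11. Longest linear sequence: 9 (steps 1–7, 10, 11); steps 8 and 9 are a side branch.

**Steps most likely to fail**

**Step 10 (key step).**
- The addition may stop after the first C–C bond through silyl transfer to the enolate.
- The enolate may expel O1 and open the pyranone.
- The diene may isomerise by silyl migration before it adds.
- Electrophiles derived from the sulfenic acid may sulfenylate the new ring.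

The fallback is known chemistry, the organocatalytic asymmetric oxa-Michael route to flavanones, and runs from 5 to 22. Commercial 2,4,6-trihydroxyacetophenone is silylated twice (TBSCl, imidazole, DMF), leaving one chelated ortho hydroxyl free, to give 2-hydroxy-4,6-bis(tert-butyldimethylsilyloxy)acetophenone F1. C-Acylation (LiHMDS, Boc2O, THF, −78 °C) gives the tert-butyl β-keto ester F2. Knoevenagel condensation of F2 with 5 (piperidine, AcOH, 4 Å MS, toluene) gives the alkylidene keto ester F3. A cinchona-alkaloid thiourea of the pseudoenantiomeric series that leads to 2S closes the pyranone by intramolecular oxa-Michael addition (toluene, −25 °C) to the chromanone-3-carboxylate F4. TsOH (toluene, 80 °C) cleaves the tert-butyl ester and decarboxylates to the dibromo flavanone F5, while no prenyl group is yet present. The conditions of step 6 give the tetrasilyl ether F6. The conditions of step 11 with twice the reagent give 22.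

**Step 6.**
- Oxidative addition may be slow at C–Br bonds that are flanked on both sides.
- The sulfide may inhibit palladium.
- Coupling may occur at the γ-terminus of the prenyl group.
- The aryl–palladium species may carbopalladate the neighbouring enone.
- Protodebromination may compete.

The fallback runs from 5 to 14. It moves the prenylation to the aldehyde and brings sulfur in as a nucleophile that is already a sulfoxide, so that neither a sulfur electrophile nor an oxidant meets the prenyl groups. Stille coupling of 5 with 11 gives 4,5-bis(tert-butyldimethylsilyloxy)-2,3-diprenylbenzaldehyde F7. Here the ortho formyl group activates the first C–Br bond, and forcing conditions are allowed because no stereocentre is at stake. A titanium–BINOL-catalysed Mukaiyama aldol addition of 1-(tert-butylthio)-1-(trimethylsilyloxy)ethene gives, after mild acidic work-up, the (S)-β-hydroxy thioester F8. Claisen-type acylation of lithiated methyl p-tolyl sulfoxide (3 equiv, THF, −78 °C) gives the hydroxy keto sulfoxide F9. N,N-Dimethylformamide dimethyl acetal (toluene, rt) formylates the active methylene group, and the hydroxyl group closes the ring with loss of dimethylamine, as known for δ-hydroxy-β-keto esters. This gives 14.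

**Step 4.**
- Facial selectivity may be poor, or turnover slow, with the ortho-bromo aldehyde.
- Enantiopurity may erode in the acid-induced ring closure.

The fallback runs from 5 to 8 under auxiliary control with separable diastereomers. The titanium enolate of N-acetyl-4-isopropyl-1,3-thiazolidine-2-thione (TiCl4, i-Pr2NEt, CH2Cl2, −78 °C) adds to 5 to give the acetate aldol adduct F10, which is brought to a single diastereomer by chromatography. The auxiliary antipode that leads to the S carbinol is used. MeNHOMe·HCl and imidazole give the Weinreb amide F11. Ethynylmagnesium bromide (3 equiv, THF, 0 °C) gives the β-hydroxy ynone F12. Gold(I)- or silver(I)-catalysed 6-endo-dig cycloisomerisation gives 8.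

**Further compounds**

F1 | step 10 | 2-hydroxy-4,6-bis(tert-butyldimethylsilyloxy)acetophenone | CC(=O)c1c(O)cc(O[Si](C)(C)C(C)(C)C)cc1O[Si](C)(C)C(C)(C)C
F2 | step 10 | tert-butyl 3-[2-hydroxy-4,6-bis(tert-butyldimethylsilyloxy)phenyl]-3-oxopropanoate | CC(C)(C)OC(=O)CC(=O)c1c(O)cc(O[Si](C)(C)C(C)(C)C)cc1O[Si](C)(C)C(C)(C)C
F3 | step 10 | tert-butyl 2-[2-hydroxy-4,6-bis(TBSO)benzoyl]-3-[2,3-dibromo-4,5-bis(TBSO)phenyl]acrylate (E/Z not defined) | CC(C)(C)OC(=O)C(=Cc1cc(O[Si](C)(C)C(C)(C)C)c(O[Si](C)(C)C(C)(C)C)c(Br)c1Br)C(=O)c1c(O)cc(O[Si](C)(C)C(C)(C)C)cc1O[Si](C)(C)C(C)(C)C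
F4 | step 10 | tert-butyl (2S)-2-[2,3-dibromo-4,5-bis(TBSO)phenyl]-5,7-bis(TBSO)-4-oxochromane-3-carboxylate (C3 labile, not defined) | Brc1c([C@@H]2C(C(=O)OC(C)(C)C)C(=O)c3c(O[Si](C)(C)C(C)(C)C)cc(O[Si](C)(C)C(C)(C)C)cc3O2)cc(O[Si](C)(C)C(C)(C)C)c(O[Si](C)(C)C(C)(C)C)c1Br
F5 | step 10 | (S)-2-[2,3-dibromo-4,5-bis(TBSO)phenyl]-5,7-bis(TBSO)chroman-4-one | Brc1c([C@@H]2CC(=O)c3c(O[Si](C)(C)C(C)(C)C)cc(O[Si](C)(C)C(C)(C)C)cc3O2)cc(O[Si](C)(C)C(C)(C)C)c(O[Si](C)(C)C(C)(C)C)c1Br
F6 | step 10 | (S)-5,7,4',5'-tetra-O-TBS-abyssinin III | CC(C)=CCc1c([C@@H]2CC(=O)c3c(O[Si](C)(C)C(C)(C)C)cc(O[Si](C)(C)C(C)(C)C)cc3O2)cc(O[Si](C)(C)C(C)(C)C)c(O[Si](C)(C)C(C)(C)C)c1CC=C(C)C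
F7 | step 6 | 4,5-bis(tert-butyldimethylsilyloxy)-2,3-bis(3-methylbut-2-enyl)benzaldehyde | CC(C)=CCc1c(C=O)cc(O[Si](C)(C)C(C)(C)C)c(O[Si](C)(C)C(C)(C)C)c1CC=C(C)C
F8 | step 6 | S-tert-butyl (S)-3-[4,5-bis(TBSO)-2,3-diprenylphenyl]-3-hydroxypropanethioate | CC(C)=CCc1c([C@@H](O)CC(=O)SC(C)(C)C)cc(O[Si](C)(C)C(C)(C)C)c(O[Si](C)(C)C(C)(C)C)c1CC=C(C)C
F9 | step 6 | (4S)-4-[4,5-bis(TBSO)-2,3-diprenylphenyl]-4-hydroxy-1-(p-tolylsulfinyl)butan-2-one (sulfur configuration immaterial, not drawn) | CC(C)=CCc1c([C@@H](O)CC(=O)CS(=O)c2ccc(C)cc2)cc(O[Si](C)(C)C(C)(C)C)c(O[Si](C)(C)C(C)(C)C)c1CC=C(C)C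
F10 | step 4 | (S)-3-[2,3-dibromo-4,5-bis(TBSO)phenyl]-3-hydroxy-1-(4-isopropyl-2-thioxo-1,3-thiazolidin-3-yl)propan-1-one (auxiliary stereochemistry not shown) | Brc1c([C@@H](O)CC(=O)N2C(=S)SCC2C(C)C)cc(O[Si](C)(C)C(C)(C)C)c(O[Si](C)(C)C(C)(C)C)c1Br
F11 | step 4 | (S)-3-[2,3-dibromo-4,5-bis(TBSO)phenyl]-3-hydroxy-N-methoxy-N-methylpropanamide | Brc1c([C@@H](O)CC(=O)N(C)OC)cc(O[Si](C)(C)C(C)(C)C)c(O[Si](C)(C)C(C)(C)C)c1Br
F12 | step 4 | (S)-5-[2,3-dibromo-4,5-bis(TBSO)phenyl]-5-hydroxypent-1-yn-3-one | Brc1c([C@@H](O)CC(=O)C#C)cc(O[Si](C)(C)C(C)(C)C)c(O[Si](C)(C)C(C)(C)C)c1Br
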